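**Retrosynthetic overview**
1. The last skeletal bond cut is the one between the central CH2 of the 1,3-diketone and the ring B carbonyl: enolate acylation of a ring A acetophenone with a 4-silyloxybenzoyl chloride, then removal of both silyl ethers.
2. The strategy rests on ring A, a benzene ring with four adjacent substituted carbons: C1' (diketone acyl), C2' (OMe), C3' (prenyl) and C4' (free OH). Only the oxygen next to the acyl carbon is methylated.
3. Ring A is therefore built rather than functionalised: a (4+2) cycloaddition of 1-methoxy-2-prenyl-3-silyloxycyclohexa-1,3-diene with but-3-yn-2-one forms the C1'–C2' and C5'–C6' bonds, and loss of ethylene aromatises the adduct (Alder–Rickert).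
4. The diene comes from cyclohexane-1,3-dione by C-prenylation, O-methylation under basic conditions and kinetic α'-enolisation/silylation, so the prenyl group and the O-methyl/O-silyl differentiation are set before any arene exists.
5. Ring order: ring B is bought (4-hydroxybenzoic acid); ring A is the only ring formed, in step 4.

Key step: step 4

Assumption: the β-diketone of the target is drawn in the diketo form; it is expected to exist mainly as its hydrogen-bonded enol tautomer, which is the same compound. The target has no stereocentre.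

**Route**

Step 1
Reactants: 1 cyclohexane-1,3-dione; 2 prenyl bromide (1-bromo-3-methylbut-2-ene)
Product: 3 2-(3-methylbut-2-enyl)cyclohexane-1,3-dione
Conditions: KOH (1.0 equiv), H2O, 1 in slight excess, 0 °C → rt; acidify cold to pH 4, extract
Reagents that add atoms: none
Why: SN2 C-alkylation of the ambident 1,3-dione enolate, in which water hydrogen-bonds the enolate oxygens and steers the soft allylic bromide to C2, and the acidic product is separated from neutral O-alkyl and dialkyl by-products by base extraction.

Step 2
Reactants: 3 2-(3-methylbut-2-enyl)cyclohexane-1,3-dione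
Product: 4 3-methoxy-2-(3-methylbut-2-enyl)cyclohex-2-en-1-one
Conditions: Me2SO4 (1.2 equiv), K2CO3 (1.5 equiv), acetone, reflux
Reagents that add atoms: dimethyl sulfate, COS(=O)(=O)OC
Why: O-alkylation of the potassium enolate of a 2-substituted cyclic 1,3-dione with a hard methylating agent gives the vinylogous ester (the dione is symmetric, so only one enol ether can form), and the basic medium avoids the acid-promoted cyclisation of the enol onto the prenyl double bond.

Step 3
Reactants: 4 3-methoxy-2-(3-methylbut-2-enyl)cyclohex-2-en-1-one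
Product: 6 1-methoxy-2-(3-methylbut-2-enyl)-3-(tert-butyldimethylsilyloxy)cyclohexa-1,3-diene, via lithium dienolate 5 (not isolated)
Conditions: LiN(i-Pr)2 (1.1 equiv), THF, −78 °C; TBSCl (1.2 equiv), DMPU, −78 °C → rt; pentane, filtration, no acidic work-up
Reagents that add atoms: tert-butyldimethylsilyl chloride, CC(C)(C)[Si](C)(C)Cl
Why: Kinetic deprotonation of a 3-alkoxycyclohex-2-enone with a hindered lithium amide occurs at the α' methylene (Stork–Danheiser regiochemistry), and O-silylation of the cross-conjugated enolate gives the 1-methoxy-3-silyloxy diene.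

Step 4
Reactants: 6 1-methoxy-2-(3-methylbut-2-enyl)-3-(tert-butyldimethylsilyloxy)cyclohexa-1,3-diene; 7 but-3-yn-2-one
Product: 9 1-[4-(tert-butyldimethylsilyloxy)-2-methoxy-3-(3-methylbut-2-enyl)phenyl]ethanone, via bicyclo[2.2.2]octadiene adduct 8 (not isolated)
Conditions: 7 (1.5 equiv), BHT (cat.), toluene, sealed tube, base-washed glass, 80 °C then 150 °C
Reagents that add atoms: none
Why: A thermal, normal-electron-demand (4+2) cycloaddition joins the diene termini C1 (methoxy-bearing) and C4 (CH) of 6 to the two alkyne carbons of 7 to give the bicyclo[2.2.2]octa-2,5-diene 8, and on further heating a retro-(4+2) reaction expels the saturated C5–C6 bridge as ethylene, driven by aromatisation (Alder–Rickert reaction). The closest known reaction type is the Alder–Rickert benzannulation of 1-alkoxy-3-silyloxycyclohexa-1,3-dienes with acetylenic ketones and esters, which gives resorcinol derivatives with the two oxygens differentiated. Ring A is closed by this intermolecular cycloaddition, which forms the ring bonds C(OMe)–C(acyl) and CH–CH, and the cycloreversion then only unmasks the arene. No stereocentre is created in 9; the two bridgehead centres of racemic 8 are erased when ethylene leaves. The step needs regioselectivity: the 3-silyloxy group directly and the 1-methoxy group vinylogously both raise the HOMO coefficient at the CH terminus C4, which therefore bonds to the β-carbon of the ynone, so the acetyl-bearing carbon ends up next to the methoxy-bearing carbon. The methoxy group sits at a bridgehead of 8 and has no elimination pathway, so it is carried into the arene, while the silyl enol ether becomes the aryl silyl ether para to the acetyl group.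

Step 5
Reactants: 10 4-hydroxybenzoic acid
Product: 11 tert-butyldimethylsilyl 4-(tert-butyldimethylsilyloxy)benzoate
Conditions: TBSCl (2.3 equiv), imidazole (5 equiv), DMF, rt
Reagents that add atoms: tert-butyldimethylsilyl chloride, CC(C)(C)[Si](C)(C)Cl
Why: Imidazole-mediated silylation masks the phenol and turns the acid into a silyl ester, which can be converted into the acid chloride without free HCl.

Step 6
Reactants: 11 tert-butyldimethylsilyl 4-(tert-butyldimethylsilyloxy)benzoate
Product: 12 4-(tert-butyldimethylsilyloxy)benzoyl chloride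
Conditions: (COCl)2 (1.2 equiv), DMF (cat.), CH2Cl2, 0 °C → rt; evaporate under high vacuum, use crude
Reagents that add atoms: oxalyl chloride, O=C(Cl)C(=O)Cl
Why: The chloroiminium salt formed from oxalyl chloride and catalytic DMF converts a silyl ester directly into the acid chloride under neutral conditions, with loss of TBSCl, CO and CO2, so the aryl silyl ether is left intact.

Step 7
Reactants: 9 1-[4-(tert-butyldimethylsilyloxy)-2-methoxy-3-(3-methylbut-2-enyl)phenyl]ethanone; 12 4-(tert-butyldimethylsilyloxy)benzoyl chloride
Product: 15 1-[4-(tert-butyldimethylsilyloxy)-2-methoxy-3-(3-methylbut-2-enyl)phenyl]-3-[4-(tert-butyldimethylsilyloxy)phenyl]propane-1,3-dione, via lithium enolate 13 (not isolated), via lithium diketonate 14 (not isolated)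
Conditions: LiN(SiMe3)2 (2.2 equiv), THF, −78 °C; 12 (1.05 equiv), −78 → 0 °C; aq. NH4Cl
Reagents that add atoms: none
Why: Claisen-type C-acylation of a methyl ketone lithium enolate by an aroyl chloride, in which the second equivalent of base converts the more acidic β-diketone into its chelated lithium enolate 14 and so prevents proton transfer to unreacted enolate, and in which no alkoxide is released that could cleave the aryl silyl ethers.

Step 8
Reactants: 15 1-[4-(tert-butyldimethylsilyloxy)-2-methoxy-3-(3-methylbut-2-enyl)phenyl]-3-[4-(tert-butyldimethylsilyloxy)phenyl]propane-1,3-dione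
Product: 16 1-[4-hydroxy-2-methoxy-3-(3-methylbut-2-enyl)phenyl]-3-(4-hydroxyphenyl)propane-1,3-dione (target)
Conditions: Bu4NF (2.5 equiv), AcOH (2.5 equiv), THF, 0 °C; pH 7 buffer
Reagents that add atoms: none
Why: Fluoride cleaves both aryl Si–O bonds by forming the strong Si–F bond, while acetic acid buffers the phenoxides and the diketonate, so neither retro-Claisen cleavage of the β-diketone nor any reaction at the prenyl group is expected.

**Compound list**
1 | cyclohexane-1,3-dione | O=C1CCCC(=O)C1 | starting material
2 | prenyl bromide (1-bromo-3-methylbut-2-ene) | CC(C)=CCBr | starting material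
3 | 2-(3-methylbut-2-enyl)cyclohexane-1,3-dione | CC(C)=CCC1C(=O)CCCC1=O | intermediate
4 | 3-methoxy-2-(3-methylbut-2-enyl)cyclohex-2-en-1-one | COC1=C(CC=C(C)C)C(=O)CCC1 | intermediate
5 | lithium 5-methoxy-6-(3-methylbut-2-enyl)cyclohexa-1,5-dien-1-olate (not isolated) | [Li+].COC1=C(CC=C(C)C)C([O-])=CCC1 | intermediate
6 | 1-methoxy-2-(3-methylbut-2-enyl)-3-(tert-butyldimethylsilyloxy)cyclohexa-1,3-diene, also named tert-butyl{[5-methoxy-6-(3-methylbut-2-enyl)cyclohexa-1,5-dien-1-yl]oxy}dimethylsilane | COC1=C(CC=C(C)C)C(O[Si](C)(C)C(C)(C)C)=CCC1 | intermediate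
7 | but-3-yn-2-one | CC(=O)C#C | starting material
8 | 1-[5-(tert-butyldimethylsilyloxy)-1-methoxy-6-(3-methylbut-2-enyl)bicyclo[2.2.2]octa-2,5-dien-2-yl]ethanone (racemic, relative configuration fixed by the bicycle, not isolated) | COC12CCC(C=C1C(C)=O)C(O[Si](C)(C)C(C)(C)C)=C2CC=C(C)C | intermediate
9 | 1-[4-(tert-butyldimethylsilyloxy)-2-methoxy-3-(3-methylbut-2-enyl)phenyl]ethanone | CC(=O)c1ccc(O[Si](C)(C)C(C)(C)C)c(CC=C(C)C)c1OC | intermediate
10 | 4-hydroxybenzoic acid | OC(=O)c1ccc(O)cc1 | starting material
11 | tert-butyldimethylsilyl 4-(tert-butyldimethylsilyloxy)benzoate | CC(C)(C)[Si](C)(C)OC(=O)c1ccc(O[Si](C)(C)C(C)(C)C)cc1 | intermediate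
12 | 4-(tert-butyldimethylsilyloxy)benzoyl chloride | CC(C)(C)[Si](C)(C)Oc1ccc(C(=O)Cl)cc1 | intermediate
13 | lithium 1-[4-(tert-butyldimethylsilyloxy)-2-methoxy-3-(3-methylbut-2-enyl)phenyl]ethen-1-olate (not isolated) | [Li+].C=C([O-])c1ccc(O[Si](C)(C)C(C)(C)C)c(CC=C(C)C)c1OC | intermediate
14 | lithium (Z)-1-[4-(tert-butyldimethylsilyloxy)-2-methoxy-3-(3-methylbut-2-enyl)phenyl]-3-[4-(tert-butyldimethylsilyloxy)phenyl]-3-oxoprop-1-en-1-olate (chelated, not isolated) | [Li+].COc1c(/C([O-])=C/C(=O)c2ccc(O[Si](C)(C)C(C)(C)C)cc2)ccc(O[Si](C)(C)C(C)(C)C)c1CC=C(C)C | intermediate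
15 | 1-[4-(tert-butyldimethylsilyloxy)-2-methoxy-3-(3-methylbut-2-enyl)phenyl]-3-[4-(tert-butyldimethylsilyloxy)phenyl]propane-1,3-dione | COc1c(C(=O)CC(=O)c2ccc(O[Si](C)(C)C(C)(C)C)cc2)ccc(O[Si](C)(C)C(C)(C)C)c1CC=C(C)C | intermediate
16 | 1-[4-hydroxy-2-methoxy-3-(3-methylbut-2-enyl)phenyl]-3-(4-hydroxyphenyl)propane-1,3-dione | COc1c(C(=O)CC(=O)c2ccc(O)cc2)ccc(O)c1CC=C(C)C | target

**Step count**
Total steps: 8. Longest linear sequence: 6 (steps 1, 2, 3, 4, 7, 8).

**Steps most likely to fail**

Step 4. The volatile terminal ynone may be lost to thermal oligomerisation, and the congested, acid-sensitive silyl dienol ether may be protodesilylated before it cycloadds, so that conversion to the arene stalls. The fallback sets out from diene 6 and returns at acetophenone 9. It brings the acyl carbon in at the ester oxidation level with a thermally robust dienophile and makes the methyl ketone afterwards. Diene 6 is heated with an excess of commercial methyl propiolate F1 (toluene or neat, sealed tube, 150 °C); the bicyclic adduct F2 (not isolated) loses ethylene to give methyl 4-(tert-butyldimethylsilyloxy)-2-methoxy-3-(3-methylbut-2-enyl)benzoate F3. Treatment of F3 with MeNH(OMe)·HCl and i-PrMgCl (THF, −20 °C) should give the N-methoxy-N-methylamide F4, and MeMgBr (THF, 0 °C) should then give 9.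

Step 7. O-acylation of enolate 13 and a second acylation of diketonate 14 may compete with the wanted C-acylation. The fallback sets out from acetophenone 9 and returns at diketone 15. It replaces the acylation by an aldol addition and an oxidation. Enolate 13, made with LiN(i-Pr)2 in THF at −78 °C, is added to commercial 4-(tert-butyldimethylsilyloxy)benzaldehyde F5 to give the racemic β-hydroxy ketone 3-hydroxy-1-[4-(tert-butyldimethylsilyloxy)-2-methoxy-3-(3-methylbut-2-enyl)phenyl]-3-[4-(tert-butyldimethylsilyloxy)phenyl]propan-1-one F6. Oxidation of F6 with Dess–Martin periodinane (NaHCO3, CH2Cl2, rt) should give 15; the carbinol stereocentre is removed in this oxidation.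

Step 1. O-alkylation and double C-alkylation of the dione enolate, together with hydrolysis of the allylic bromide in water, may leave little of the mono-C-prenyl dione. The fallback sets out from prenyl bromide 2 and returns at dione 3. It replaces enolate alkylation by alkylation of a masked dione. Commercial 1,5-dimethoxycyclohexa-1,4-diene F7 is deprotonated at C6, the methylene between the two enol ether carbons, with t-BuLi in THF/HMPA at −78 °C. The resulting pentadienyl lithium F8 (not isolated) is alkylated with 2 at its central carbon to give 1,5-dimethoxy-6-(3-methylbut-2-enyl)cyclohexa-1,4-diene F9. Brief hydrolysis of both enol ethers (1 M HCl, acetone, rt) should give 3.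

**Further compounds**
F1 | step 4 | methyl propiolate (commercial input) | COC(=O)C#C
F2 | step 4 | methyl 5-(tert-butyldimethylsilyloxy)-1-methoxy-6-(3-methylbut-2-enyl)bicyclo[2.2.2]octa-2,5-diene-2-carboxylate (racemic, not isolated) | COC(=O)C1=CC2CCC1(OC)C(CC=C(C)C)=C2O[Si](C)(C)C(C)(C)C
F3 | step 4 | methyl 4-(tert-butyldimethylsilyloxy)-2-methoxy-3-(3-methylbut-2-enyl)benzoate | COC(=O)c1ccc(O[Si](C)(C)C(C)(C)C)c(CC=C(C)C)c1OC
F4 | step 4 | 4-(tert-butyldimethylsilyloxy)-N,2-dimethoxy-N-methyl-3-(3-methylbut-2-enyl)benzamide | CON(C)C(=O)c1ccc(O[Si](C)(C)C(C)(C)C)c(CC=C(C)C)c1OC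
F5 | step 7 | 4-(tert-butyldimethylsilyloxy)benzaldehyde (commercial input) | CC(C)(C)[Si](C)(C)Oc1ccc(C=O)cc1
F6 | step 7 | 3-hydroxy-1-[4-(tert-butyldimethylsilyloxy)-2-methoxy-3-(3-methylbut-2-enyl)phenyl]-3-[4-(tert-butyldimethylsilyloxy)phenyl]propan-1-one (racemic) | COc1c(C(=O)CC(O)c2ccc(O[Si](C)(C)C(C)(C)C)cc2)ccc(O[Si](C)(C)C(C)(C)C)c1CC=C(C)C
F7 | step 1 | 1,5-dimethoxycyclohexa-1,4-diene (commercial input) | COC1=CCC=C(OC)C1
F8 | step 1 | (2,6-dimethoxycyclohexa-2,5-dien-1-yl)lithium (not isolated) | [Li+].COC1=CCC=C(OC)[CH-]1
F9 | step 1 | 1,5-dimethoxy-6-(3-methylbut-2-enyl)cyclohexa-1,4-diene | COC1=CCC=C(OC)C1CC=C(C)C
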